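A small charge, [starting material] = 0.032 M with [catalyst] = 54 µM, is to stand for at most 6.0 min, and the question is when it holds most isomer of the product and how much.

the same everywhere: catalyst 54 µM

| run | starting material | remark | time |
|---|---|---|---|
| west | 0.045 M | run made earlier |  |
| south-east | 0.070 M | run made earlier |  |
| flask | 0.032 M |  | 6.0 min |

- west (time / min: isomer of the product / %, target / %, starting material / %): 1.50: 15, 21, 65; 2.00: 19, 22, 58; 2.50: 25, 22, 53; 4.00: 34, 29, 39; 5.00: 39, 28, 32
- south-east (time / min: isomer of the product / %, target / %, starting material / %): 1.50: 14, 20, 64; 2.00: 21, 20, 58; 2.50: 26, 22, 56; 4.00: 34, 26, 39; 5.00: 41, 30, 34

(each reading ± 1.5 percentage points)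

- when, up to 6.0 min, the flask holds most isomer of the product
- the amount of isomer of the product, in percent of the starting material charged, at that time



Two chemists read these runs. Both carry the percent curves over to the flask, since the west and south-east runs, at the same catalyst and with different charges, read alike within the scatter. Both see isomer still rising at 40.0% on average at 5.00 min, so both put the peak at the end of the window. They part over what becomes of the starting material lost after that. The first holds that target now grows slowly, so that of about 6 points of starting material lost, target takes about 1 and isomer the rest. The second, whose reckoning is mine, takes target and isomer as a pair in fast balance (a pre-equilibrium), so that each new portion divides by the isomer share, isomer over target plus isomer, 58.0% as read from the last readings of both runs. Starting material averages 39.0% at 4.00 min and 33.0% at 5.00 min; if the next minute takes the same fraction, 27.9% remains, a loss of 5.1 percentage points, and isomer reaches 42.9%.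

The forecast stands with the first chemist, at 45% after 6 min, with “no sign of a maximum”.

The simulated flask peaks at 6.00 min with 43.4%.

    target + catalyst ⇌ isomer of the product + catalyst, rate k1*[catalyst]*[target] forward; the back reaction follows from the equilibrium constant (K = 1.70, k = 325 /M/s)
    starting material + catalyst ⇌ target + catalyst, rate k2*[starting material]*[catalyst] forward; the back reaction follows from the equilibrium constant (K = 1.70, k = 93.4 /M/s)

In the flask at 6.00 min, the target and isomer step relaxes with a half-life of 0.414 min, shorter than the 1.44 min of the step from starting material and short against the 6.0 min of the run. The first chemist's split, tilted towards isomer, shows later in the flask: from 6.00 min to 60.0 min it loses 10 points of starting material, while isomer gains 8.3 points, more than the 2.2 points that target gains.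

With 1.4 × 10⁻⁴ M of catalyst, 18% of starting material is left at 6.00 min, so the isomer share, applied to the extra 10 points lost beyond the flask, gives 49.3% isomer. The simulation gives 51.4%.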